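**Retrosynthetic overview**
1. End game: the angelate goes on last onto O‑8 (4‑OH masked as a silyl ether); the crotonoyl ketone is unveiled from an allylic alcohol with MnO2.
2. Key disconnection: the C3a–C8a bond and the trans‑fused γ‑lactone are made in one flask. A furanose lactol (latent C8a aldehyde) is attacked by a butenolide‑embedded allylboronate, closing the cycloheptane, and the lactone then moves from O‑4 to O‑8a.
3. The butenolide boronate comes from a γ‑hydroxy ynoate (asymmetric propiolate addition to a C4 aldehyde, then hydroalumination/borylmethylation).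
4. C6 (methyl) and C7 (tertiary carbinol) come from a Hoppe homoaldol addition to a D‑glucose‑derived 3‑ulose; sugar C1, C2, C3, C4–C5 become C8a, C8, C7 and the crotonoyl C1′–C2′.
5. Ring order: temporary butenolide (step 9), then cycloheptane and γ‑lactone together (step 10).

Numbering used throughout (target as cyclohepta[b]furan‑2‑one): O1, C2(=O), C3(=CH2), C3a, C4(OH), C5, C6(CH3), C7(OH, crotonoyl), C8(O‑angelate), C8a(O1).

Assumption: the ProPhenol enantiomer written in step 8 is taken to be the one that gives the (S)‑carbinol; if its sense of induction is the opposite, the equally available antipode is used.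

Step 1
Reactants: 1 1,2-O-isopropylidene-α-D-glucofuranose
Product: 2 1,2-O-isopropylidene-α-D-xylo-pentodialdo-1,4-furanose
Conditions: NaIO4, H2O/MeOH, 0 °C to rt
Reagents that add atoms: none
Why: Malaprade glycol cleavage of the only vicinal diol (C5/C6) gives the C5 aldehyde and leaves the stereocentres C1–C4 untouched.

Step 2
Reactants: 2 1,2-O-isopropylidene-α-D-xylo-pentodialdo-1,4-furanose
Product: 3 (5E)-5,6,7-trideoxy-1,2-O-isopropylidene-α-D-xylo-hept-5-enofuranose
Conditions: CrCl2, CH3CHI2, THF, rt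
Reagents that add atoms: 1,1-diiodoethane, CC(I)I
Why: Takai–Utimoto ethylidenation through a gem-dichromium reagent gives the (E)-propenyl group (the future crotonoyl C2′–C4′) and tolerates the free 3-OH.

Step 3
Reactants: 3 (5E)-5,6,7-trideoxy-1,2-O-isopropylidene-α-D-xylo-hept-5-enofuranose
Product: 4 (5E)-5,6,7-trideoxy-1,2-O-isopropylidene-α-D-erythro-hept-5-enofuranos-3-ulose
Conditions: Dess–Martin periodinane, NaHCO3, CH2Cl2, 0 °C to rt
Reagents that add atoms: none
Why: Dess–Martin oxidation under buffered, non-enolising conditions turns the secondary 3-OH into the ketone that becomes C7.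

Step 4
Reactants: 5 (E)-but-2-en-1-ol; 6 N,N-diisopropylcarbamoyl chloride
Product: 7 (E)-but-2-en-1-yl N,N-diisopropylcarbamate
Conditions: NaH, THF, 0 °C to reflux
Reagents that add atoms: none
Why: O-carbamoylation of the sodium alkoxide (addition–elimination at the carbamoyl chloride) installs the directing group needed for the homoaldol reaction.

Step 5
Reactants: 7 (E)-but-2-en-1-yl N,N-diisopropylcarbamate; 4 (5E)-5,6,7-trideoxy-1,2-O-isopropylidene-α-D-erythro-hept-5-enofuranos-3-ulose
Product: 10 3-C-[(1S,2Z)-3-(N,N-diisopropylcarbamoyloxy)-1-methylprop-2-en-1-yl]-5,6,7-trideoxy-1,2-O-isopropylidene-α-D-ribo-hept-5(E)-enofuranose (tertiary 3-OH on the α face), via α-lithio carbamate 8 (not isolated), via allyltitanium reagent 9 (not isolated)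
Conditions: n-BuLi, (−)-sparteine, pentane/cyclohexane, −78 °C; Ti(OiPr)4, −78 °C; then 4, THF, −78 to −40 °C; aq. NH4Cl
Reagents that add atoms: none
Why: Hoppe homoaldol reaction: sparteine-mediated lithiation gives the (S)-lithio carbamate, Li→Ti exchange with inversion gives the (R)-allyltitanium, and this adds through a Zimmerman–Traxler chair (syn-SE2′) to the ketone face opposite the 1,2-acetonide, so the reagent sets C6 (S, methyl) and the substrate sets C7, the Z-enol carbamate being a masked C4 aldehyde.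

Step 6
Reactants: 10 the homoaldol adduct
Product: 11 3-O-triethylsilyl ether of 10
Conditions: TESOTf, 2,6-lutidine, CH2Cl2, −78 to 0 °C
Reagents that add atoms: triethylsilyl trifluoromethanesulfonate, CC[Si](CC)(CC)OS(=O)(=O)C(F)(F)F
Why: Silyl triflate silylation of the hindered tertiary alcohol prevents lactol formation with the aldehyde released in the next step.

Step 7
Reactants: 11 3-O-triethylsilyl ether of 10
Product: 13 3-C-[(2S)-4-oxobutan-2-yl]-3-O-triethylsilyl-5,6,7-trideoxy-1,2-O-isopropylidene-α-D-ribo-hept-5(E)-enofuranose, via lithium enolate 12 (not isolated)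
Conditions: MeLi, THF, −78 to −30 °C; then AcOH/aq. NH4Cl, −78 °C
Reagents that add atoms: none
Why: Hoppe-type deblocking, in which MeLi attacks the carbamate carbonyl and releases the aldehyde enolate, whose protonation gives the C4 aldehyde with no stereocentre at risk (C5 is CH2).

Step 8
Reactants: 13 the C4 aldehyde; 14 methyl propiolate
Product: 15 3-C-[(2S,4S)-4-hydroxy-7-methoxy-7-oxohept-5-yn-2-yl]-3-O-triethylsilyl-5,6,7-trideoxy-1,2-O-isopropylidene-α-D-ribo-hept-5(E)-enofuranose
Conditions: Me2Zn, (R,R)-ProPhenol (20 mol%), PhMe, 0 °C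
Reagents that add atoms: none
Why: Trost zinc–ProPhenol alkynylation, in which the dinuclear zinc catalyst delivers the zinc propiolate to one aldehyde face and sets the C4 carbinol (S) under catalyst control.

Step 9
Reactants: 15 the γ-hydroxy ynoate; 16 2-(iodomethyl)-4,4,5,5-tetramethyl-1,3,2-dioxaborolane
Product: 18 3-C-{(2S)-1-[(2S)-5-oxo-4-(pinacolborylmethyl)-2,5-dihydrofuran-2-yl]propan-2-yl}-3-O-triethylsilyl-5,6,7-trideoxy-1,2-O-isopropylidene-α-D-ribo-hept-5(E)-enofuranose, via hydroxy enoate boronate 17 (not isolated)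
Conditions: DIBAL-H, HMPA, THF, 0 °C; then 16, rt; aq. Rochelle salt; silica gel
Reagents that add atoms: none
Why: Tsuda–Saegusa conjugate syn-hydroalumination of the ynoate and Hall-type trapping of the α-alanyl acrylate with the iodomethylboronate give the 2-alkoxycarbonyl allylboronate with the carbinol carbon cis to the ester, which lactonises to the butenolide with C4 unchanged.

Step 10
Reactants: 18 the butenolide allylboronate
Product: 21 4,7,8-trihydroxy-7-[(E)-1-hydroxybut-2-en-1-yl]-6-methyl-3-methylidene-octahydro-2H-cyclohepta[b]furan-2-one (trans-fused lactone on O-8a; ring stereocentres as in 27; side-chain carbinol = sugar C4, retained), via lactol 19 (not isolated), via cis-fused lactone 20 (not isolated)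
Conditions: TFA/H2O (9:1), 0 °C; then PhMe, 80 °C; then PPTS (cat.), PhMe, 60 °C
Reagents that add atoms: none
Why: Proposed new method: aqueous acid removes the acetonide and the silyl ether, and the open-chain C8a aldehyde in equilibrium with lactol 19 is captured by the butenolide-embedded 2-(alkoxycarbonyl)allylboronate in an intramolecular Zimmerman–Traxler allylboration, where the new C3a–C8a bond forms on the butenolide face that carries the tether (cis-fused lactone 20, so O-4 and the acrylate carbon are cis, C3a R) and the ring-locked E-type allyl unit gives the anti adduct (new O-8a trans to the acrylate, C8a R), after which mild acid equilibrates the cis-fused lactone on O-4 to the trans-fused lactone on O-8a; the closest known chemistry is the tandem allylboration–lactonisation of 2-alkoxycarbonyl allylboronates and the relactonisation of hydroxylated sesquiterpene lactones.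

Step 11
Reactants: 21 the trans-fused lactone tetraol
Product: 22 7-[(E)-but-2-enoyl]-4,7,8-trihydroxy-6-methyl-3-methylidene-octahydro-2H-cyclohepta[b]furan-2-one (stereocentres as in 27)
Conditions: MnO2, CH2Cl2, rt
Reagents that add atoms: none
Why: MnO2 oxidises only the allylic secondary alcohol to the (E)-enone, the non-allylic secondary and tertiary alcohols being inert.

Step 12
Reactants: 22 the enone triol
Product: 23 4-O-triethylsilyl ether of 22
Conditions: TESOTf (1.05 equiv), 2,6-lutidine, CH2Cl2, −78 °C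
Reagents that add atoms: triethylsilyl trifluoromethanesulfonate, CC[Si](CC)(CC)OS(=O)(=O)C(F)(F)F
Why: Kinetic silylation takes the least hindered secondary alcohol (4-OH) in preference to the neopentyl-type 8-OH next to the quaternary C7 and to the tertiary 7-OH.

Step 13
Reactants: 23 4-O-triethylsilyl ether of 22; 24 angelic acid
Product: 26 4-O-triethylsilyl ether of the target, via mixed anhydride 25 (not isolated)
Conditions: 2,4,6-trichlorobenzoyl chloride, Et3N, PhMe, rt; then 23, PhMe, 75 °C
Reagents that add atoms: none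
Why: Yamaguchi-type esterification through the angelic 2,4,6-trichlorobenzoic mixed anhydride acylates the only free secondary alcohol without a nucleophilic catalyst, which preserves the Z (angelate) geometry.

Step 14
Reactants: 26 4-O-triethylsilyl ether of the target
Product: 27 (3aS,4S,6S,7S,8S,8aR)-7-[(E)-but-2-enoyl]-4,7-dihydroxy-6-methyl-3-methylidene-2-oxo-octahydro-2H-cyclohepta[b]furan-8-yl (Z)-2-methylbut-2-enoate
Conditions: HF·pyridine, THF/pyridine, 0 °C
Reagents that add atoms: none
Why: Fluoride-mediated desilylation under buffered, non-basic conditions frees the 4-OH without translactonisation, angelate isomerisation or conjugate addition.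

**Compound list**
1 | 1,2-O-isopropylidene-α-D-glucofuranose | OC[C@@H](O)[C@@H]1[C@@H]([C@@H]2[C@H](O1)OC(O2)(C)C)O | starting material
2 | 1,2-O-isopropylidene-α-D-xylo-pentodialdo-1,4-furanose | O=C[C@@H]1[C@@H]([C@@H]2[C@H](O1)OC(O2)(C)C)O | intermediate
3 | (5E)-5,6,7-trideoxy-1,2-O-isopropylidene-α-D-xylo-hept-5-enofuranose | C/C=C/[C@@H]1[C@@H]([C@@H]2[C@H](O1)OC(O2)(C)C)O | intermediate
4 | (5E)-5,6,7-trideoxy-1,2-O-isopropylidene-α-D-erythro-hept-5-enofuranos-3-ulose | C/C=C/[C@@H]1C(=O)[C@@H]2[C@H](O1)OC(O2)(C)C | intermediate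
5 | (E)-but-2-en-1-ol | C/C=C/CO | starting material
6 | N,N-diisopropylcarbamoyl chloride | CC(C)N(C(C)C)C(=O)Cl | starting material
7 | (E)-but-2-en-1-yl N,N-diisopropylcarbamate | C/C=C/COC(=O)N(C(C)C)C(C)C | intermediate
8 | (S,E)-1-lithiobut-2-en-1-yl N,N-diisopropylcarbamate ((−)-sparteine complex) | C/C=C/[C@@H](OC(=O)N(C(C)C)C(C)C)[Li] | intermediate
9 | (R,E)-1-(triisopropoxytitanio)but-2-en-1-yl N,N-diisopropylcarbamate | C/C=C/[C@H](OC(=O)N(C(C)C)C(C)C)[Ti](OC(C)C)(OC(C)C)OC(C)C | intermediate
10 | 3-C-[(1S,2Z)-3-(N,N-diisopropylcarbamoyloxy)-1-methylprop-2-en-1-yl]-5,6,7-trideoxy-1,2-O-isopropylidene-α-D-ribo-hept-5(E)-enofuranose | C/C=C/[C@@H]1[C@](O)([C@@H](C)/C=C\OC(=O)N(C(C)C)C(C)C)[C@@H]2[C@H](O1)OC(O2)(C)C | intermediate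
11 | 3-O-triethylsilyl ether of 10 | C/C=C/[C@@H]1[C@](O[Si](CC)(CC)CC)([C@@H](C)/C=C\OC(=O)N(C(C)C)C(C)C)[C@@H]2[C@H](O1)OC(O2)(C)C | intermediate
12 | lithium (Z)-enolate of aldehyde 13 | C/C=C/[C@@H]1[C@](O[Si](CC)(CC)CC)([C@@H](C)/C=C\O[Li])[C@@H]2[C@H](O1)OC(O2)(C)C | intermediate
13 | 3-C-[(2S)-4-oxobutan-2-yl]-3-O-triethylsilyl-5,6,7-trideoxy-1,2-O-isopropylidene-α-D-ribo-hept-5(E)-enofuranose | C/C=C/[C@@H]1[C@](O[Si](CC)(CC)CC)([C@@H](C)CC=O)[C@@H]2[C@H](O1)OC(O2)(C)C | intermediate
14 | methyl propiolate | C#CC(=O)OC | starting material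
15 | 3-C-[(2S,4S)-4-hydroxy-7-methoxy-7-oxohept-5-yn-2-yl]-3-O-triethylsilyl-5,6,7-trideoxy-1,2-O-isopropylidene-α-D-ribo-hept-5(E)-enofuranose | C/C=C/[C@@H]1[C@](O[Si](CC)(CC)CC)([C@@H](C)C[C@H](O)C#CC(=O)OC)[C@@H]2[C@H](O1)OC(O2)(C)C | intermediate
16 | 2-(iodomethyl)-4,4,5,5-tetramethyl-1,3,2-dioxaborolane | ICB1OC(C)(C)C(C)(C)O1 | starting material
17 | open-chain (Z)-4-hydroxy-2-(pinacolborylmethyl)-2-enoate formed from 15 (carbinol carbon cis to CO2Me) | C/C=C/[C@@H]1[C@](O[Si](CC)(CC)CC)([C@@H](C)C[C@H](O)/C=C(/CB3OC(C)(C)C(C)(C)O3)C(=O)OC)[C@@H]2[C@H](O1)OC(O2)(C)C | intermediate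
18 | 3-C-{(2S)-1-[(2S)-5-oxo-4-(pinacolborylmethyl)-2,5-dihydrofuran-2-yl]propan-2-yl}-3-O-triethylsilyl-5,6,7-trideoxy-1,2-O-isopropylidene-α-D-ribo-hept-5(E)-enofuranose | C/C=C/[C@@H]1[C@](O[Si](CC)(CC)CC)([C@@H](C)C[C@@H]3OC(=O)C(CB4OC(C)(C)C(C)(C)O4)=C3)[C@@H]2[C@H](O1)OC(O2)(C)C | intermediate
19 | free furanose lactol of 18 (no acetonide, no silyl group; anomeric mixture) | C/C=C/[C@@H]1[C@](O)([C@@H](C)C[C@@H]2OC(=O)C(CB3OC(C)(C)C(C)(C)O3)=C2)[C@@H](O)C(O)O1 | intermediate
20 | cis-fused α-methylene lactone closed on O-4, with free 8a-OH, 8-OH, 7-OH and 7-[(E)-1-hydroxybut-2-enyl] (stereocentres as in 27) | C=C1C(=O)O[C@H]2C[C@H](C)[C@@](O)([C@H](O)/C=C/C)[C@@H](O)[C@H](O)[C@@H]12 | intermediate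
21 | 4,7,8-trihydroxy-7-[(E)-1-hydroxybut-2-en-1-yl]-6-methyl-3-methylidene-octahydro-2H-cyclohepta[b]furan-2-one (trans-fused, stereocentres as in 27) | C=C1C(=O)O[C@@H]2[C@@H]1[C@@H](O)C[C@H](C)[C@@](O)([C@H](O)/C=C/C)[C@H]2O | intermediate
22 | 7-[(E)-but-2-enoyl]-4,7,8-trihydroxy-6-methyl-3-methylidene-octahydro-2H-cyclohepta[b]furan-2-one (stereocentres as in 27) | C=C1C(=O)O[C@@H]2[C@@H]1[C@@H](O)C[C@H](C)[C@@](O)(C(=O)/C=C/C)[C@H]2O | intermediate
23 | 4-O-triethylsilyl ether of 22 | C=C1C(=O)O[C@@H]2[C@@H]1[C@@H](O[Si](CC)(CC)CC)C[C@H](C)[C@@](O)(C(=O)/C=C/C)[C@H]2O | intermediate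
24 | angelic acid, (Z)-2-methylbut-2-enoic acid | C/C=C(/C)C(=O)O | starting material
25 | (Z)-2-methylbut-2-enoic 2,4,6-trichlorobenzoic anhydride | C/C=C(/C)C(=O)OC(=O)c1c(Cl)cc(Cl)cc1Cl | intermediate
26 | 4-O-triethylsilyl ether of 27 | C=C1C(=O)O[C@@H]2[C@@H]1[C@@H](O[Si](CC)(CC)CC)C[C@H](C)[C@@](O)(C(=O)/C=C/C)[C@H]2OC(=O)/C(C)=C\C | intermediate
27 | (3aS,4S,6S,7S,8S,8aR)-7-[(E)-but-2-enoyl]-4,7-dihydroxy-6-methyl-3-methylidene-2-oxo-octahydro-2H-cyclohepta[b]furan-8-yl (Z)-2-methylbut-2-enoate | C=C1C(=O)O[C@@H]2[C@@H]1[C@@H](O)C[C@H](C)[C@@](O)(C(=O)/C=C/C)[C@H]2OC(=O)/C(C)=C\C | target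

**Step count and risks**
Total step count: 14. Longest linear sequence: 13 (steps 1–3 and 5–14, from 1).

Three steps most likely to fail:

Step 10 (one-flask ring closure and lactone shift). The seven-membered allylboration on a free lactol is unprecedented. The ring-fusion outcome rests on a transition-state model. The lactone shift to O-8a is assumed to be thermodynamically downhill, which is not established for this ring system. Fallback: it sets out from 20, isolated by stopping before the PPTS stage, and comes back at 27. The cis-fused lactone is kept as an internal protecting group for O-4 and the lactone shift becomes the last operation. MnO2 oxidises the allylic alcohol to give the enone of the cis-fused lactone F3. TESOTf/2,6-lutidine silylates the less hindered 8a-OH to give the 8a-O-triethylsilyl ether F4. Yamaguchi angeloylation of the remaining secondary 8-OH gives the 8-O-angelate F5. HF·pyridine followed by camphorsulfonic acid then frees the 8a-OH, which relactonises onto the acrylate and releases the 4-OH, giving 27.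

Step 5 (homoaldol addition to the enolisable, β,γ-unsaturated 3-ulose). Enolisation or double-bond migration in 4, or a mismatched reagent/substrate pairing, could erode yield or selectivity. Fallback: it sets out from 4 and comes back at 13. A Marshall-type chiral allenylzinc reagent is used in place of the crotyl carbamate, made from the but-3-yn-2-yl mesylate enantiomer that transfers its chirality to the S methyl centre, with Pd(OAc)2/PPh3 and Et2Zn. It adds to the same ketone face and gives the homopropargylic tertiary alcohol F1. TESOTf/2,6-lutidine gives its triethylsilyl ether F2. Anti-Markovnikov hydroboration–oxidation of the terminal alkyne (Cy2BH, then NaBO3) gives aldehyde 13.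

Step 13 (angeloylation of the hindered 8-OH). The alcohol sits next to a quaternary carbon, and forcing conditions risk Z→E isomerisation to the tiglate. Fallback: it sets out from 23 and comes back at 26. The Z-alkene is built after acylation. Esterification of 23 with 2-[bis(2,2,2-trifluoroethoxy)phosphoryl]propanoic acid (DIC, DMAP) gives the phosphonopropanoate ester F6. Still–Gennari olefination with acetaldehyde (KHMDS, 18-crown-6, THF, −78 °C) then gives the Z-configured 2-methylbut-2-enoate 26.

**Further compounds**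
F1 | step 5 | 3-C-[(2S)-but-3-yn-2-yl]-5,6,7-trideoxy-1,2-O-isopropylidene-α-D-ribo-hept-5(E)-enofuranose | C/C=C/[C@@H]1[C@](O)([C@@H](C)C#C)[C@@H]2[C@H](O1)OC(O2)(C)C
F2 | step 5 | 3-O-triethylsilyl ether of F1 | C/C=C/[C@@H]1[C@](O[Si](CC)(CC)CC)([C@@H](C)C#C)[C@@H]2[C@H](O1)OC(O2)(C)C
F3 | step 10 | enone of cis-fused lactone 20 (7-[(E)-but-2-enoyl], free 8a-OH, 8-OH, 7-OH) | C=C1C(=O)O[C@H]2C[C@H](C)[C@@](O)(C(=O)/C=C/C)[C@@H](O)[C@H](O)[C@@H]12
F4 | step 10 | 8a-O-triethylsilyl ether of F3 | C=C1C(=O)O[C@H]2C[C@H](C)[C@@](O)(C(=O)/C=C/C)[C@@H](O)[C@H](O[Si](CC)(CC)CC)[C@@H]12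
F5 | step 10 | 8-O-angelate of F4 | C=C1C(=O)O[C@H]2C[C@H](C)[C@@](O)(C(=O)/C=C/C)[C@@H](OC(=O)/C(C)=C\C)[C@H](O[Si](CC)(CC)CC)[C@@H]12
F6 | step 13 | 8-O-{2-[bis(2,2,2-trifluoroethoxy)phosphoryl]propanoyl} derivative of 23 (α-carbon epimers) | C=C1C(=O)O[C@@H]2[C@@H]1[C@@H](O[Si](CC)(CC)CC)C[C@H](C)[C@@](O)(C(=O)/C=C/C)[C@H]2OC(=O)C(C)P(=O)(OCC(F)(F)F)OCC(F)(F)F
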